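**Strategy.** Everything rests on cutting ring A of the flavanone across C7–C8 and C4a–C8a, so that a four-carbon cyclobutenone (C7, C6, C5, C4a) and a two-carbon ynol silyl ether (C8, C8a) assemble the hexasubstituted phloroglucinol core in one thermal cascade. That single operation places the C6 methyl and C8 prenyl groups and delivers the three ring A oxygens in three different states: O7 as free phenol, O1 (on C8a) as silyl ether and O5 as ethyl ether, with C4a–H as the only open site for ring C. The precursors are racemic 3-ethoxy-4-methylcyclobutenone and the TIPS ether of the prenyl-substituted ynol. C2 is set later by rhodium-catalysed arylation of a chromone.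

Key step: step 3

Assumption: the sense of induction in step 9 is taken from the cyclic-enone model for biaryl bisphosphine rhodium catalysts ((S)-ligand gives (2S)); a first run is to confirm it, and the (R)-ligand is used if the sense proves opposite.
Assumption: ethoxyacetylene (hexanes solution), ethyl 4-methylpent-3-enoate, ethynylmagnesium bromide (THF solution) and 4-methoxyphenylboronic acid are taken as commercial.

**Step 1**
Reactants: 1 propionyl chloride; 2 ethoxyacetylene
Product: 4 3-ethoxy-4-methylcyclobut-2-en-1-one (racemic), via methylketene 3 (not isolated)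
Conditions: 1 added over 4 h to 2 (2 equiv) and Et3N (1.2 equiv), Et2O, 0 °C to rt
Reagents that add atoms: none
Why: Dehydrochlorination keeps methylketene at low concentration, and in the ketene–alkyne [2+2] cycloaddition the unsubstituted, nucleophilic carbon of the ynol ether bonds to the ketene carbonyl carbon, which places ethoxy at C3 and methyl at C4 of the cyclobutenone; the C4 stereocentre is racemic and is lost in step 3.

**Step 2**
Reactants: 5 ethyl 4-methylpent-3-enoate
Product: 8 triisopropyl[(5-methylhex-4-en-1-yn-1-yl)oxy]silane, via dibromo enolate 6 (not isolated), via lithium ynolate 7 (not isolated)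
Conditions: CH2Br2, lithium 2,2,6,6-tetramethylpiperidide, THF, −78 °C; add 5; LiN(SiMe3)2; n-BuLi, −78 to 0 °C; i-Pr3SiCl, −78 °C to rt
Reagents that add atoms: dibromomethane, BrCBr; triisopropylsilyl chloride, CC(C)[Si](Cl)(C(C)C)C(C)C
Why: Kowalski ester homologation, in which dibromomethyllithium adds to the ester carbonyl at −78 °C faster than it removes the allylic alpha proton, bromine–lithium exchange on the dibromo enolate triggers the 1,2-shift of the prenyl group that gives the ynolate, and the bulky silyl chloride traps the ynolate on oxygen.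

**Step 3**
Reactants: 4 3-ethoxy-4-methylcyclobut-2-en-1-one; 8 triisopropyl[(5-methylhex-4-en-1-yn-1-yl)oxy]silane
Product: 13 5-ethoxy-6-methyl-2-(3-methylbut-2-en-1-yl)-3-[(triisopropylsilyl)oxy]phenol, via vinylketene 9 (not isolated), via vinylcyclobutenone 10 (not isolated), via dienylketene 11 (not isolated), via cyclohexadienone 12 (not isolated)
Conditions: 4 (1.0 equiv), 8 (1.2 equiv), toluene, 80 °C then 110 °C, sealed tube, argon
Reagents that add atoms: none
Why: Thermal conrotatory 4π opening of 4 gives ethoxy vinylketene 9, whose ketene C=C adds to the electron-rich triple bond of 8 in a [2+2] cycloaddition to give 4-alkenylcyclobutenone 10; a second 4π opening gives dienylketene 11, a 6π electrocyclisation gives dienone 12, and tautomerisation gives phenol 13. The closest known reaction type is the Danheiser benzannulation of cyclobutenones with siloxyalkynes to resorcinol monosilyl ethers. Ring A is closed by disrotatory 6π electrocyclisation, which joins the former ketene carbon (C7) to the methyl-bearing carbon (C6), after the two components have been joined through C7–C8 and C4a–C8a. No stereocentre is created, and the one in racemic 4 disappears on aromatisation. The only selectivity needed is the orientation of the ketene–alkyne [2+2] step: the oxygen lone pair of the ynol ether polarises the triple bond so that its prenyl-bearing carbon (C8) attacks the ketene carbonyl carbon (C7) and the silyloxy carbon (C8a) bonds to C4a. The triple bond is far more nucleophilic than the trisubstituted prenyl alkene, which therefore stays out of the cycloaddition, and the reversible second ring opening funnels either geometry of the dienylketene into the cyclisation.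

**Step 4**
Reactants: 13 5-ethoxy-6-methyl-2-(3-methylbut-2-en-1-yl)-3-[(triisopropylsilyl)oxy]phenol
Product: 14 {[5-ethoxy-3-(methoxymethoxy)-4-methyl-2-(3-methylbut-2-en-1-yl)phenyl]oxy}triisopropylsilane
Conditions: MOMCl, i-Pr2NEt, CH2Cl2, 0 to 40 °C
Reagents that add atoms: chloromethyl methyl ether, COCCl
Why: O-alkylation of the hindered O7 phenol (Williamson-type acetal formation) installs a cap that tolerates fluoride, Grignard reagents, MnO2 and the rhodium step, while the silyl ether on O1 is inert to amine base.

**Step 5**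
Reactants: 14 {[5-ethoxy-3-(methoxymethoxy)-4-methyl-2-(3-methylbut-2-en-1-yl)phenyl]oxy}triisopropylsilane
Product: 15 5-ethoxy-3-(methoxymethoxy)-4-methyl-2-(3-methylbut-2-en-1-yl)phenol
Conditions: Bu4NF, THF, 0 °C; aq NH4Cl
Reagents that add atoms: none
Why: Fluoride-induced desilylation frees the O1 phenol alone, because the MOM acetal on O7 and the ethyl ether on O5 do not react with fluoride.

**Step 6**
Reactants: 15 5-ethoxy-3-(methoxymethoxy)-4-methyl-2-(3-methylbut-2-en-1-yl)phenol
Product: 17 6-ethoxy-2-hydroxy-4-(methoxymethoxy)-5-methyl-3-(3-methylbut-2-en-1-yl)benzaldehyde, via benzylic alcohol 16 (not isolated)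
Conditions: MgCl2, Et3N, (CH2O)n, MeCN, reflux; cold 1 M aq HCl work-up
Reagents that add atoms: paraformaldehyde (as formaldehyde), C=O
Why: Casnati–Skattebøl ortho-formylation, in which the magnesium phenoxide delivers formaldehyde only to the ortho carbon, C4a being the single free ortho position, and a second formaldehyde oxidises the hydroxymethyl intermediate by hydride transfer.

**Step 7**
Reactants: 17 6-ethoxy-2-hydroxy-4-(methoxymethoxy)-5-methyl-3-(3-methylbut-2-en-1-yl)benzaldehyde; 18 ethynylmagnesium bromide
Product: 19 3-ethoxy-2-(1-hydroxyprop-2-yn-1-yl)-5-(methoxymethoxy)-4-methyl-6-(3-methylbut-2-en-1-yl)phenol (racemic)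
Conditions: 18 (3 equiv), THF, 0 °C to rt; aq NH4Cl; used crude
Reagents that add atoms: none
Why: Grignard 1,2-addition to the aldehyde after the first equivalent has deprotonated the phenol gives the propargylic alcohol, whose new stereocentre is left racemic because the next step removes it.

**Step 8**
Reactants: 19 3-ethoxy-2-(1-hydroxyprop-2-yn-1-yl)-5-(methoxymethoxy)-4-methyl-6-(3-methylbut-2-en-1-yl)phenol
Product: 21 5-ethoxy-7-(methoxymethoxy)-6-methyl-8-(3-methylbut-2-en-1-yl)-4H-chromen-4-one, via ynone 20 (not isolated)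
Conditions: MnO2, CH2Cl2, rt; filter; DMAP (10 mol %), CH2Cl2, rt
Reagents that add atoms: none
Why: MnO2 oxidises the benzylic propargylic alcohol to the ynone, and the ortho phenol then adds to the unsubstituted alkyne terminus in a DMAP-catalysed 6-endo-dig oxa-Michael cyclisation that closes ring C with O1 as the ring oxygen.

**Step 9**
Reactants: 21 5-ethoxy-7-(methoxymethoxy)-6-methyl-8-(3-methylbut-2-en-1-yl)-4H-chromen-4-one; 22 4-methoxyphenylboronic acid
Product: 23 (2S)-5-ethoxy-2-(4-methoxyphenyl)-7-(methoxymethoxy)-6-methyl-8-(3-methylbut-2-en-1-yl)-2,3-dihydro-4H-chromen-4-one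
Conditions: 22 (3 equiv), [Rh(OH)(cod)]2 (2.5 mol %), (S)-(6,6'-dimethoxybiphenyl-2,2'-diyl)bis[bis(3,4,5-trifluorophenyl)phosphine] (5.5 mol %), toluene/H2O, 30–50 °C
Reagents that add atoms: none
Why: Rhodium-catalysed asymmetric 1,4-addition of an arylboronic acid to a chromone (Hayashi–Miyaura reaction), in which the aryl–rhodium complex of the chiral bisphosphine inserts C2=C3 with the aryl group delivered to the Re face of C2 to set (2S), and water protonates the rhodium enolate before it can expel the C8a aryloxide.

**Step 10**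
Reactants: 23 (2S)-5-ethoxy-2-(4-methoxyphenyl)-7-(methoxymethoxy)-6-methyl-8-(3-methylbut-2-en-1-yl)-2,3-dihydro-4H-chromen-4-one
Product: 24 (2S)-5-ethoxy-7-hydroxy-2-(4-methoxyphenyl)-6-methyl-8-(3-methylbut-2-en-1-yl)-2,3-dihydro-4H-chromen-4-one
Conditions: 3 M aq HCl, MeOH, rt
Reagents that add atoms: none
Why: Acid-catalysed transacetalisation removes the MOM group as dimethoxymethane, and dilute protic acid at room temperature should neither open the flavanone ring nor cyclise the prenyl group, so C2 stays (S).

**Step 11**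
Reactants: 24 (2S)-5-ethoxy-7-hydroxy-2-(4-methoxyphenyl)-6-methyl-8-(3-methylbut-2-en-1-yl)-2,3-dihydro-4H-chromen-4-one
Product: 25 (2S)-5,7-dihydroxy-2-(4-methoxyphenyl)-6-methyl-8-(3-methylbut-2-en-1-yl)-2,3-dihydro-4H-chromen-4-one
Conditions: MgI2·OEt2 (5 equiv), THF, 60 °C; aq NH4Cl/Na2S2O3
Reagents that add atoms: none
Why: Chelation-controlled ether cleavage, in which magnesium bridges the C4 carbonyl and O5, iodide removes the ethyl group by SN2 attack, the unchelated 4'-methyl ether stays, and the absence of base avoids enolisation and ring opening at C2.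

**Compound list**
1 | propionyl chloride | CCC(=O)Cl | starting material
2 | ethoxyacetylene | CCOC#C | starting material
3 | methylketene (prop-1-en-1-one) | CC=C=O | intermediate
4 | 3-ethoxy-4-methylcyclobut-2-en-1-one (racemic) | CCOC1=CC(=O)C1C | intermediate
5 | ethyl 4-methylpent-3-enoate | CCOC(=O)CC=C(C)C | starting material
6 | lithium 1,1-dibromo-5-methylhexa-1,4-dien-2-olate | [Li+].[O-]C(CC=C(C)C)=C(Br)Br | intermediate
7 | lithium 5-methylhex-4-en-1-yn-1-olate | [Li+].[O-]C#CCC=C(C)C | intermediate
8 | triisopropyl[(5-methylhex-4-en-1-yn-1-yl)oxy]silane | CC(C)=CCC#CO[Si](C(C)C)(C(C)C)C(C)C | intermediate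
9 | (3Z)-3-ethoxypenta-1,3-dien-1-one | O=C=C/C(OCC)=C/C | intermediate
10 | 4-[(1Z)-1-ethoxyprop-1-en-1-yl]-2-(3-methylbut-2-en-1-yl)-3-[(triisopropylsilyl)oxy]cyclobut-2-en-1-one (racemic) | O=C1C(CC=C(C)C)=C(O[Si](C(C)C)(C(C)C)C(C)C)C1/C(OCC)=C/C | intermediate
11 | (3E,5Z)-5-ethoxy-2-(3-methylbut-2-en-1-yl)-3-[(triisopropylsilyl)oxy]hepta-1,3,5-trien-1-one | O=C=C(CC=C(C)C)/C(O[Si](C(C)C)(C(C)C)C(C)C)=C\C(OCC)=C\C | intermediate
12 | 5-ethoxy-6-methyl-2-(3-methylbut-2-en-1-yl)-3-[(triisopropylsilyl)oxy]cyclohexa-2,4-dien-1-one (racemic) | O=C1C(CC=C(C)C)=C(O[Si](C(C)C)(C(C)C)C(C)C)C=C(OCC)C1C | intermediate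
13 | 5-ethoxy-6-methyl-2-(3-methylbut-2-en-1-yl)-3-[(triisopropylsilyl)oxy]phenol | CCOc1cc(O[Si](C(C)C)(C(C)C)C(C)C)c(CC=C(C)C)c(O)c1C | intermediate
14 | {[5-ethoxy-3-(methoxymethoxy)-4-methyl-2-(3-methylbut-2-en-1-yl)phenyl]oxy}triisopropylsilane | CCOc1cc(O[Si](C(C)C)(C(C)C)C(C)C)c(CC=C(C)C)c(OCOC)c1C | intermediate
15 | 5-ethoxy-3-(methoxymethoxy)-4-methyl-2-(3-methylbut-2-en-1-yl)phenol | CCOc1cc(O)c(CC=C(C)C)c(OCOC)c1C | intermediate
16 | 3-ethoxy-2-(hydroxymethyl)-5-(methoxymethoxy)-4-methyl-6-(3-methylbut-2-en-1-yl)phenol | CCOc1c(CO)c(O)c(CC=C(C)C)c(OCOC)c1C | intermediate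
17 | 6-ethoxy-2-hydroxy-4-(methoxymethoxy)-5-methyl-3-(3-methylbut-2-en-1-yl)benzaldehyde | CCOc1c(C=O)c(O)c(CC=C(C)C)c(OCOC)c1C | intermediate
18 | ethynylmagnesium bromide | C#C[Mg]Br | starting material
19 | 3-ethoxy-2-(1-hydroxyprop-2-yn-1-yl)-5-(methoxymethoxy)-4-methyl-6-(3-methylbut-2-en-1-yl)phenol (racemic) | CCOc1c(C(O)C#C)c(O)c(CC=C(C)C)c(OCOC)c1C | intermediate
20 | 1-[6-ethoxy-2-hydroxy-4-(methoxymethoxy)-5-methyl-3-(3-methylbut-2-en-1-yl)phenyl]prop-2-yn-1-one | CCOc1c(C(=O)C#C)c(O)c(CC=C(C)C)c(OCOC)c1C | intermediate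
21 | 5-ethoxy-7-(methoxymethoxy)-6-methyl-8-(3-methylbut-2-en-1-yl)-4H-chromen-4-one | CCOc1c(C)c(OCOC)c(CC=C(C)C)c2OC=CC(=O)c12 | intermediate
22 | 4-methoxyphenylboronic acid | COc1ccc(B(O)O)cc1 | starting material
23 | (2S)-5-ethoxy-2-(4-methoxyphenyl)-7-(methoxymethoxy)-6-methyl-8-(3-methylbut-2-en-1-yl)-2,3-dihydro-4H-chromen-4-one | COc1ccc([C@@H]2CC(=O)c3c(OCC)c(C)c(OCOC)c(CC=C(C)C)c3O2)cc1 | intermediate
24 | (2S)-5-ethoxy-7-hydroxy-2-(4-methoxyphenyl)-6-methyl-8-(3-methylbut-2-en-1-yl)-2,3-dihydro-4H-chromen-4-one | COc1ccc([C@@H]2CC(=O)c3c(OCC)c(C)c(O)c(CC=C(C)C)c3O2)cc1 | intermediate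
25 | (2S)-5,7-dihydroxy-2-(4-methoxyphenyl)-6-methyl-8-(3-methylbut-2-en-1-yl)-2,3-dihydro-4H-chromen-4-one | COc1ccc([C@@H]2CC(=O)c3c(O)c(C)c(O)c(CC=C(C)C)c3O2)cc1 | target

**Step count.** Total: 11 steps. Longest linear sequence: 10 steps (step 1 or step 2, then steps 3 to 11).

**Steps most likely to fail**

Step 3. The ethoxy group stabilises cyclobutenone 4 as a vinylogous ester, so its electrocyclic opening may need temperatures at which the vinylketene dimerises or acylates the product phenol and the ynol ether degrades. The fallback generates the same vinylketene at room temperature from an acyclic acid chloride, so that only the second stage of the cascade needs heat. It sets out from 8 and commercial ethyl 3-oxopentanoate. Enol ether formation with triethyl orthoformate and catalytic acid should give ethyl (2E)-3-ethoxypent-2-enoate F1. Saponification (KOH, aqueous ethanol, careful acidification) should give (2E)-3-ethoxypent-2-enoic acid F2. 1-Chloro-N,N,2-trimethylprop-1-en-1-amine under neutral conditions should give (2E)-3-ethoxypent-2-enoyl chloride F3. Slow addition of F3 to 8 and Et3N in toluene at room temperature should effect 1,4-dehydrochlorination. Allylic strain with the acyl group keeps the terminal methyl group away from C2 during the gamma-deprotonation, so the ketene formed should be 9 itself. The fallback rejoins the route at 9, which 8 traps to 10, and warming to 110 °C completes the cascade to 13.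

Step 9. The peri ethoxy group and the C8 prenyl group crowd both ends of the enone, so the facial discrimination of the aryl transfer may fall short of what simple chromones give. The fallback reaches the single enantiomer by resolution instead of enantioselective bond formation. It sets out from 21 and 22. Arylation with [Rh(OH)(cod)]2 alone, without chiral ligand, should give the racemic form of the flavanone, rac-5-ethoxy-2-(4-methoxyphenyl)-7-(methoxymethoxy)-6-methyl-8-(3-methylbut-2-en-1-yl)-2,3-dihydro-4H-chromen-4-one F4. Noyori–Ikariya transfer hydrogenation (RuCl[(R,R)-TsDPEN](p-cymene), HCO2H/Et3N, rt), stopped near half conversion, should reduce the (2R) enantiomer to the cis alcohol (2R,4R)-5-ethoxy-2-(4-methoxyphenyl)-7-(methoxymethoxy)-6-methyl-8-(3-methylbut-2-en-1-yl)-3,4-dihydro-2H-chromen-4-ol F5 and leave the (2S) ketone. The catalyst enantiomer follows the aryl ketone model and is to be checked on the racemate. Chromatography separates ketone from alcohol, and the fallback returns to the route at 23.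

Step 11. An ethyl group leaves more slowly than a methyl group under iodide attack, so long heating with the Lewis acid may let the prenyl group cyclise onto the free O7 hydroxyl or erode C2 by reversible ring opening. The fallback moves the de-ethylation to the achiral chromone and ends with protic acid only. It sets out from 21. MgI2·OEt2 in THF/toluene at 80 °C meets no stereocentre and no free hydroxyl next to the prenyl group, and should give 5-hydroxy-7-(methoxymethoxy)-6-methyl-8-(3-methylbut-2-en-1-yl)-4H-chromen-4-one F6. NaH and MOMCl in DMF should cap the chelated hydroxyl to give 5,7-bis(methoxymethoxy)-6-methyl-8-(3-methylbut-2-en-1-yl)-4H-chromen-4-one F7. The rhodium arylation of step 9 with 22 should give (2S)-5,7-bis(methoxymethoxy)-2-(4-methoxyphenyl)-6-methyl-8-(3-methylbut-2-en-1-yl)-2,3-dihydro-4H-chromen-4-one F8. One treatment with 3 M aq HCl in MeOH at room temperature removes both acetals, and the fallback comes back to the route at 25.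

**Further compounds**
F1 | step 3 | ethyl (2E)-3-ethoxypent-2-enoate | CCOC(=O)/C=C(\CC)OCC
F2 | step 3 | (2E)-3-ethoxypent-2-enoic acid | OC(=O)/C=C(\CC)OCC
F3 | step 3 | (2E)-3-ethoxypent-2-enoyl chloride | ClC(=O)/C=C(\CC)OCC
F4 | step 9 | rac-5-ethoxy-2-(4-methoxyphenyl)-7-(methoxymethoxy)-6-methyl-8-(3-methylbut-2-en-1-yl)-2,3-dihydro-4H-chromen-4-one | COc1ccc(C2CC(=O)c3c(OCC)c(C)c(OCOC)c(CC=C(C)C)c3O2)cc1
F5 | step 9 | (2R,4R)-5-ethoxy-2-(4-methoxyphenyl)-7-(methoxymethoxy)-6-methyl-8-(3-methylbut-2-en-1-yl)-3,4-dihydro-2H-chromen-4-ol | COc1ccc([C@H]2C[C@@H](O)c3c(OCC)c(C)c(OCOC)c(CC=C(C)C)c3O2)cc1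
F6 | step 11 | 5-hydroxy-7-(methoxymethoxy)-6-methyl-8-(3-methylbut-2-en-1-yl)-4H-chromen-4-one | Oc1c(C)c(OCOC)c(CC=C(C)C)c2OC=CC(=O)c12
F7 | step 11 | 5,7-bis(methoxymethoxy)-6-methyl-8-(3-methylbut-2-en-1-yl)-4H-chromen-4-one | COCOc1c(C)c(OCOC)c(CC=C(C)C)c2OC=CC(=O)c12
F8 | step 11 | (2S)-5,7-bis(methoxymethoxy)-2-(4-methoxyphenyl)-6-methyl-8-(3-methylbut-2-en-1-yl)-2,3-dihydro-4H-chromen-4-one | COc1ccc([C@@H]2CC(=O)c3c(OCOC)c(C)c(OCOC)c(CC=C(C)C)c3O2)cc1
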